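Remark on numbering: in every 1,2‑dioxane the ring is numbered as in the target (O1, O2, C3 with the acetate arm or its precursor, C4 with ethyl, C5, quaternary C6); chain carbons are primed (C1' on C6, stereocentre C4').
Remark on chemistry: the 3‑methoxy‑1,2‑dioxanes 31–34 are carried as mixtures of C3 anomers, because both ionise to the same cation 35; their SMILES leave C3 open.

## Analysis of the target

Target 36 is a monocyclic 1,2‑dioxane with a methyl acetate arm at C3, an ethyl group at C4 and, at the quaternary C6, an ethyl group and a (2E,4R,5E)‑4‑ethyl‑2‑methylocta‑2,5‑dienyl chain. The ring centres are 3R,4R,6R: the acetate arm, the C4 ethyl group and the dienyl chain lie on one face and the C6 ethyl group on the other, so the chair with C4‑ethyl and the chain equatorial holds the acetate arm axial. The fourth stereocentre, C4', is doubly allylic and is insulated from the ring by the planar C2'=C3' unit, so it cannot be relayed from the ring and has to be brought in with its own control. Sensitive groups are the O–O bond (low‑valent metals, phosphines, hydride and radical reductants, hydrogenation catalysts), the C3–H next to O2 together with the β‑peroxy ester (base‑induced ring fragmentation), and the skipped diene. The hard point is C6: a peroxide‑bearing quaternary carbon whose three carbon substituents (C5, C1' and the ethyl CH2) are all methylene groups of similar size, so a diastereoselective addition to a C6 ketone or cation cannot be trusted. The strategy rests on this same feature: because all three arms are CH2 groups, C6 can be written as one terminus of a trisubstituted alkene C6=CH, the CH being the future ethyl CH2. Its configuration is then held as alkene geometry and released by a reagent‑controlled epoxidation followed by invertive opening with the peroxide nucleophile.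

## Retrosynthetic reasoning

C3–CH2 bond. Target 36 is cut between C3 and the acetate arm, giving peroxyacetal 34 and an acetate enolate equivalent that adds to the cyclic cation 35. The cut is made here because C3 is the only ring carbon at the aldehyde oxidation level, so it can serve first as the anchor for ring closure and then as the electrophile. The base‑sensitive β‑peroxy ester then appears only in the last step. The forward reaction has to place the arm cis to the C4 ethyl group.

Ethyl group at C6. The ethyl group of 34 is traced back through vinyl compound 33 and aldehyde 32 to the glycol of 31. These two carbons are the remnant of the alkene that carried the C6 information; no C–C bond to the ring is made or broken. The forward steps (glycol cleavage, methylenation, metal‑free alkene reduction) must leave the O–O bond and the chain alkenes intact.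

O1–C6 and O2–C3 bonds. Dioxane 31 is opened to epoxy alcohol 29 through hydroperoxy diol 30. Both peroxide oxygens arrive as one nucleophile that attacks the tertiary epoxide carbon with inversion and is then captured by the C3 acetal as a six‑membered peroxyacetal. This places the peroxide late and makes C6 the product of a stereospecific substitution.

Epoxide. Epoxy alcohol 29 comes from (Z)‑allylic alcohol 28 by Sharpless epoxidation, and 28 from enoate 27 by ester reduction. The face of oxygen delivery is set by the chiral ligand and the relative position of the two CH2 arms by the alkene geometry, so C6 is fixed by reagent control and not by the distant C4 or C4' centres.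

C5–C6 bond (key disconnection). Enoate 27 is cut between C5 and C6 into ynoate 16 and iodide 23. This is the one bond that divides the molecule into the chain half (with C4') and the ring half (with C4), and its formation by syn‑carbometalation of the triple bond creates the alkene geometry at the same time. The C5 arm is chosen as the nucleophile because metalation of the C1' arm would give an ambident allylic metal, and the ester must sit on the future ethyl carbon to provide the allylic alcohol.

Chain half. Ynoate 16 is cut at C1'–C(alkyne) into allylic bromide 14 and methyl propiolate 15. Bromide 14 goes back through alcohol 13 and silyl ether 12 to the C3'–C4' bond, formed by anti‑SN2' substitution of picolinate 4 with the alkenyl nucleophile from iodide 8. The electrophile has ethyl groups on both allyl termini, so α‑ and γ‑attack give the same constitution and only the stereochemical course matters. Iodide 8 comes from prop‑2‑yn‑1‑ol 5 via 7, and picolinate 4 from (2E)‑pent‑2‑enal 1 via 2 and 3.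

Ring half. Iodide 23 is derived from alcohol 22, which comes from imide 21 by reductive removal of the auxiliary. The C3–C4 bond of 21 is made by alkylation of the enolate of imide 19 (from 17 and 18) with a one‑carbon electrophile at the aldehyde oxidation level. The acetal is thus installed directly and no α‑chiral aldehyde is ever handled.

## Alternatives that were turned down

Alternative 1: The ring is cut at O1–C6 within the ring‑closing step. An open‑chain precursor A2, which already carries a secondary hydroperoxide on C3 and the acetate arm as a silyl‑protected hydroxyethyl group, would open the trisubstituted epoxy alcohol at its tertiary carbon under mild acid (6‑exo, inversion) to give dioxane A1.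
- For: ring closure and the C6 configuration are settled in one intramolecular, stereospecific event, and the tether enforces the regiochemistry. C3 is fixed before the ring exists, so there is no late facial question at C3; on this point it is stronger than the chosen route.
- Against: A2 needs a configurationally defined secondary hydroperoxide next to the C4 branch, realistically by displacement of a hindered sulfonate with a peroxide nucleophile (elimination competes), and this free hydroperoxide must coexist with an acid‑labile epoxide until closure. The epoxide still requires the geometrically pure trisubstituted allylic alcohol, so the problem solved by the carbocupration remains. After closure the same glycol‑to‑ethyl editing is needed, plus desilylation, oxidation to the acid in the presence of the peroxide and esterification.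
- Comparison: the chosen route brings both peroxide oxygens in one step and locks them in the ring at once, and it is about three steps shorter after the epoxide. It pays with a substrate‑controlled C3 step.

Alternative 2: The C3–C4 bond is cut as an aldol. Amino acid A6 turns butanal A5 into its enamine, which adds to silyloxy aldehyde A4 to give the anti aldol A3 with C3 and C4 set together.
- For: two adjacent centres from two simple aldehydes in one catalytic step, with catalyst control at C3, where the chosen route relies on the ring. On this point it is stronger.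
- Against: a cross‑aldol between two linear enolisable aldehydes needs slow addition and an excess of one partner. A3 is an α‑branched β‑hydroxy aldehyde prone to dehydration and epimerisation. The C3 oxygen must later be exchanged for a peroxide oxygen with inversion at a hindered secondary carbon. Above all, the aldol says nothing about C6, which would still need a separate device, and A3 has to be elaborated over several steps into a C5 nucleophile.
- Comparison: the chosen strategy puts its key step on the hardest centre, C6, and joins the two halves in that same step. The four‑step auxiliary route to 23 sets C4 with comparable reliability.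

Alternative 3: The C6–vinyl bond is cut. Bis‑peroxyketal A8 would be ionised at the ketal carbon C6 by a boron Lewis acid and the tertiary peroxycarbenium ion trapped axially by vinyl donor A9 to give A7.
- For: it is much the shortest. The dioxane ring comes from a keto aldehyde in one operation, there is no epoxide and no glycol editing, and A7 has the constitution of 33, which the chosen route reaches only at step 19. In step economy it is clearly stronger.
- Against: the C6 configuration would depend on the facial preference of a cation whose two carbon substituents are both CH2 groups; the only control element is the C4 ethyl group in a 1,3‑relationship, and no reagent can override it. Ionisation must select the C6 ketal over the C3 acetal, the homoallylic C2'=C3' alkene can participate in the C6 cation, and the nucleophile class is an extension from ordinary oxocarbenium ions.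
- Comparison: the chosen route spends roughly eight more steps to make C6 the outcome of a stereospecific relay (alkene geometry, tartrate‑controlled epoxidation, inversion) that does not depend on ring conformation.

Key step: step 14

## Route

Step 1
Reactants: 1 (2E)‑pent‑2‑enal
Product: 2 rac‑(4E)‑hept‑4‑en‑3‑ol
Conditions: EtMgBr, Et2O, −78 → 0 °C; aq. NH4Cl
Reagents that add atoms: ethylmagnesium bromide, CC[Mg]Br
Why: 1,2‑addition of a Grignard reagent to an enal; the hard nucleophile attacks the carbonyl carbon at low temperature and leaves the (E)‑alkene untouched, giving the racemic allylic alcohol.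

Step 2
Reactants: 2 rac‑(4E)‑hept‑4‑en‑3‑ol
Product: 3 (3R,4E)‑hept‑4‑en‑3‑ol
Conditions: Ti(OiPr)4 (0.1 equiv), L‑(+)‑diisopropyl tartrate (0.15 equiv), t‑BuOOH (0.6 equiv), 4 Å MS, CH2Cl2, −20 °C, run to about 55% conversion
Reagents that add atoms: none
Why: Sharpless kinetic resolution of a secondary (E)‑allylic alcohol; with the L‑(+)‑tartrate the (S)‑enantiomer should be epoxidised much faster, so the (R)‑alcohol is recovered, and its carbinol centre is the source of C4' in step 6.

Step 3
Reactants: 3 (3R,4E)‑hept‑4‑en‑3‑ol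
Product: 4 (3R,4E)‑hept‑4‑en‑3‑yl pyridine‑2‑carboxylate
Conditions: pyridine‑2‑carboxylic acid, dicyclohexylcarbodiimide, DMAP (cat.), CH2Cl2, 0 °C → rt
Reagents that add atoms: pyridine‑2‑carboxylic acid, OC(=O)c1ccccn1
Why: Steglich esterification, which does not touch the carbinol centre; the picolinate is a chelating leaving group that favours anti‑SN2' substitution.

Step 4
Reactants: 5 prop‑2‑yn‑1‑ol
Product: 7 (2E)‑3‑iodo‑2‑methylprop‑2‑en‑1‑ol, via alkenylalane 6 (not isolated)
Conditions: Me3Al (3 equiv), Cp2ZrCl2 (0.25 equiv), CH2Cl2, 0 °C → rt; then I2, THF, −30 → 0 °C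
Reagents that add atoms: trimethylaluminium, C[Al](C)C; iodine, II
Why: Negishi zirconium‑catalysed carboalumination adds methyl and aluminium syn across the terminal alkyne with methyl on the internal carbon, and iodinolysis of the C–Al bond with retention should give the (E)‑iodide only.

Step 5
Reactants: 7 (2E)‑3‑iodo‑2‑methylprop‑2‑en‑1‑ol
Product: 8 tert‑butyl{[(2E)‑3‑iodo‑2‑methylprop‑2‑en‑1‑yl]oxy}dimethylsilane
Conditions: t‑BuMe2SiCl, imidazole, CH2Cl2, 0 °C → rt
Reagents that add atoms: tert‑butyl(chloro)dimethylsilane, CC(C)(C)[Si](C)(C)Cl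
Why: standard silylation of a primary alcohol, needed so that the iodide can be lithiated.

Step 6
Reactants: 8 tert‑butyl{[(2E)‑3‑iodo‑2‑methylprop‑2‑en‑1‑yl]oxy}dimethylsilane; 4 (3R,4E)‑hept‑4‑en‑3‑yl pyridine‑2‑carboxylate
Product: 12 tert‑butyl{[(2E,4R,5E)‑4‑ethyl‑2‑methylocta‑2,5‑dien‑1‑yl]oxy}dimethylsilane, via alkenyllithium 9 (not isolated), via alkenylmagnesium bromide 10 (not isolated), via bromomagnesium dialkenylcuprate 11 (not isolated)
Conditions: 8 (3 equiv), t‑BuLi (6 equiv), Et2O, −78 °C; MgBr2·OEt2; CuBr·SMe2 (1.5 equiv), THF, −40 °C; then 4 (1 equiv), −40 → 0 °C; aq. NH4Cl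
Reagents that add atoms: none
Why: iodine–lithium exchange with retention of alkene geometry is followed by copper‑mediated anti‑SN2' allylic substitution of the secondary picolinate, whose pyridine nitrogen and carbonyl chelate magnesium and activate the leaving group. The alkenyl group is delivered to the γ‑carbon anti to the C–O bond from the conformer with the carbinol hydrogen eclipsing the alkene, which should give the new (E)‑alkene and (R) at C4' by 1,3‑chirality transfer.

Step 7
Reactants: 12 tert‑butyl{[(2E,4R,5E)‑4‑ethyl‑2‑methylocta‑2,5‑dien‑1‑yl]oxy}dimethylsilane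
Product: 13 (2E,4R,5E)‑4‑ethyl‑2‑methylocta‑2,5‑dien‑1‑ol
Conditions: n‑Bu4NF, THF, 0 °C → rt
Reagents that add atoms: none
Why: fluoride‑induced cleavage of the silyl ether; nothing else in the molecule responds to fluoride.

Step 8
Reactants: 13 (2E,4R,5E)‑4‑ethyl‑2‑methylocta‑2,5‑dien‑1‑ol
Product: 14 (2E,4R,5E)‑1‑bromo‑4‑ethyl‑2‑methylocta‑2,5‑diene
Conditions: CBr4, PPh3, CH2Cl2, 0 °C; used without storage
Reagents that add atoms: tetrabromomethane, BrC(Br)(Br)Br
Why: Appel bromination of a primary allylic alcohol by SN2 at the CH2 carbon, which at 0 °C should proceed without allylic transposition or loss of the trisubstituted alkene geometry.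

Step 9
Reactants: 14 (2E,4R,5E)‑1‑bromo‑4‑ethyl‑2‑methylocta‑2,5‑diene; 15 methyl prop‑2‑ynoate
Product: 16 methyl (5E,7R,8E)‑7‑ethyl‑5‑methylundeca‑5,8‑dien‑2‑ynoate
Conditions: CuI (1 equiv), NaI (1 equiv), K2CO3 (1.5 equiv), DMF, rt
Reagents that add atoms: none
Why: copper‑mediated coupling of a terminal alkyne with a primary allylic halide; the copper acetylide of the propiolate displaces the halide at the unhindered CH2 carbon, and the weak carbonate base at room temperature is chosen to avoid isomerising the skipped enynoate.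

Step 10
Reactants: 17 (4R)‑4‑benzyl‑1,3‑oxazolidin‑2‑one; 18 butanoyl chloride
Product: 19 (4R)‑4‑benzyl‑3‑butanoyl‑1,3‑oxazolidin‑2‑one
Conditions: n‑BuLi, THF, −78 °C; then 18, −78 → 0 °C
Reagents that add atoms: none
Why: N‑acylation of the lithiated oxazolidinone, the standard entry to an Evans imide.

Step 11
Reactants: 19 (4R)‑4‑benzyl‑3‑butanoyl‑1,3‑oxazolidin‑2‑one
Product: 21 (4R)‑4‑benzyl‑3‑[(2S)‑2‑(dimethoxymethyl)butanoyl]‑1,3‑oxazolidin‑2‑one, via chlorotitanium enolate 20 (not isolated)
Conditions: TiCl4 (1.05 equiv), i‑Pr2NEt (1.1 equiv), CH2Cl2, 0 °C; HC(OMe)3 (2 equiv), 0 °C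
Reagents that add atoms: trimethyl orthoformate, COC(OC)OC
Why: Evans alkylation of the chelated chlorotitanium (Z)‑enolate with the dimethoxycarbenium ion released from the orthoformate; the electrophile approaches the enolate face opposite the benzyl group, which sets the future C4 as (2S) and installs C3 directly as its dimethyl acetal.

Step 12
Reactants: 21 (4R)‑4‑benzyl‑3‑[(2S)‑2‑(dimethoxymethyl)butanoyl]‑1,3‑oxazolidin‑2‑one
Product: 22 (2R)‑2‑(dimethoxymethyl)butan‑1‑ol
Conditions: LiBH4, MeOH (1 equiv), Et2O, 0 °C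
Reagents that add atoms: none
Why: reductive cleavage of the imide to the primary alcohol with recovery of the auxiliary; the acetal is inert and the stereocentre never passes through an enolisable aldehyde (the descriptor changes only by priority).

Step 13
Reactants: 22 (2R)‑2‑(dimethoxymethyl)butan‑1‑ol
Product: 23 (2S)‑2‑(iodomethyl)‑1,1‑dimethoxybutane
Conditions: I2, PPh3, imidazole, CH2Cl2, 0 °C → rt
Reagents that add atoms: iodine, II
Why: Appel‑type iodination of a primary alcohol; imidazole buffers the medium so the acetal survives, and the stereocentre is not involved.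

Step 14
Reactants: 23 (2S)‑2‑(iodomethyl)‑1,1‑dimethoxybutane; 16 methyl (5E,7R,8E)‑7‑ethyl‑5‑methylundeca‑5,8‑dien‑2‑ynoate
Product: 27 methyl (2Z,5E,7R,8E)‑3‑[(2R)‑2‑(dimethoxymethyl)butyl]‑7‑ethyl‑5‑methylundeca‑2,5,8‑trienoate, via alkyllithium 24 (not isolated), via alkylcopper 25 (not isolated), via alkenylcopper adduct 26 (not isolated)
Conditions: 23 (1.3 equiv), t‑BuLi (2.6 equiv), Et2O–pentane, −78 °C; CuBr·SMe2 (1.3 equiv), THF, −78 → −40 °C; 16 (1.0 equiv), THF, −78 °C; MeOH, −78 °C, then aq. NH4Cl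
Reagents that add atoms: none
Why: Iodine–lithium exchange gives primary alkyllithium 24, a γ,γ‑dialkoxy organometallic that should be stable at −78 °C, and transmetalation gives the monoalkylcopper 25. This adds across the triple bond of 16 by syn‑carbocupration, the alkyl group going to the β‑carbon (C6) and copper to the ester‑bearing carbon on the same side, forming the C5–C6 bond. The α‑cuprio enoate 26 keeps its configuration at −78 °C, and protonation at that temperature replaces copper with retention, so the ester ends up cis to C1' and the product is the (2Z)‑enoate. The closest known reaction is the stereospecific syn‑addition of organocopper reagents to 2‑alkynoates at low temperature. No ring is closed and no stereocentre is formed; the new stereochemical element is the alkene geometry, which carries the information for C6 and is controlled only by the syn mechanism. The step needs β‑regioselectivity, secured by the polarisation of the ynoate, and syn stereoselectivity, secured by low temperature and prompt cold protonation before the adduct can equilibrate through its allenoate form. It also needs chemoselectivity over proton abstraction from the C4 methylene of 16, for which the low basicity of a monoalkylcopper speaks. The C4 stereocentre of 23 is β to the metal and cannot epimerise.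

Step 15
Reactants: 27 methyl (2Z,5E,7R,8E)‑3‑[(2R)‑2‑(dimethoxymethyl)butyl]‑7‑ethyl‑5‑methylundeca‑2,5,8‑trienoate
Product: 28 (2Z,5E,7R,8E)‑3‑[(2R)‑2‑(dimethoxymethyl)butyl]‑7‑ethyl‑5‑methylundeca‑2,5,8‑trien‑1‑ol
Conditions: i‑Bu2AlH (2.5 equiv), CH2Cl2, −78 °C; aq. KNaC4H4O6
Reagents that add atoms: none
Why: 1,2‑reduction of the enoate to the allylic alcohol with i‑Bu2AlH; at −78 °C the acetal is untouched and the (Z)‑geometry is retained.

Step 16
Reactants: 28 (2Z,5E,7R,8E)‑3‑[(2R)‑2‑(dimethoxymethyl)butyl]‑7‑ethyl‑5‑methylundeca‑2,5,8‑trien‑1‑ol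
Product: 29 [(2R,3S)‑3‑[(2R)‑2‑(dimethoxymethyl)butyl]‑3‑[(2E,4R,5E)‑4‑ethyl‑2‑methylocta‑2,5‑dien‑1‑yl]oxiran‑2‑yl]methanol
Conditions: Ti(OiPr)4 (0.1 equiv), D‑(−)‑diisopropyl tartrate (0.12 equiv), t‑BuOOH (2 equiv, anhydrous), 4 Å MS, CH2Cl2, −20 °C
Reagents that add atoms: tert‑butyl hydroperoxide, CC(C)(C)OO
Why: Sharpless asymmetric epoxidation, which reacts only at the allylic alcohol and leaves the two chain alkenes alone. The face is chosen by the tartrate: the L‑(+)‑ester turns nerol, which has the same substitution pattern, into its (2S,3R)‑epoxide, so the D‑(−)‑ester should give the (2R,3S)‑epoxide here, with the epoxide oxygen on the face of C6 opposite to the one O1 must finally occupy.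

Step 17
Reactants: 29 [(2R,3S)‑3‑[(2R)‑2‑(dimethoxymethyl)butyl]‑3‑[(2E,4R,5E)‑4‑ethyl‑2‑methylocta‑2,5‑dien‑1‑yl]oxiran‑2‑yl]methanol
Product: 31 (1R)‑1‑[(4R,6R)‑4‑ethyl‑6‑[(2E,4R,5E)‑4‑ethyl‑2‑methylocta‑2,5‑dien‑1‑yl]‑3‑methoxy‑1,2‑dioxan‑6‑yl]ethane‑1,2‑diol (C3 anomers), via hydroperoxy diol 30 (not isolated)
Conditions: H2O2 (anhydrous, Et2O, 10 equiv), H3PMo12O40 (5 mol%), Et2O, 0 °C → rt; then MeOH, camphorsulfonic acid (cat.), 0 °C; NaHCO3
Reagents that add atoms: hydrogen peroxide, OO
Why: acid‑catalysed perhydrolysis of an epoxide, in which H2O2 attacks the tertiary carbon of the 2,3‑epoxy alcohol from the back and sets C6 as (R) by inversion, followed by acid‑catalysed transacetalisation of the tertiary hydroperoxide onto the dimethyl acetal to close the six‑membered peroxyacetal. If exchange at C3 happens first and the resulting hydroperoxy acetal opens the epoxide intramolecularly, the same ring with the same C6 results. Methanol as solvent for the second stage works against capture of C3 by the glycol oxygens, and hydroperoxides bind acetal carbon far more strongly than alcohols do.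

Step 18
Reactants: 31 (1R)‑1‑[(4R,6R)‑4‑ethyl‑6‑[(2E,4R,5E)‑4‑ethyl‑2‑methylocta‑2,5‑dien‑1‑yl]‑3‑methoxy‑1,2‑dioxan‑6‑yl]ethane‑1,2‑diol
Product: 32 (4R,6R)‑4‑ethyl‑6‑[(2E,4R,5E)‑4‑ethyl‑2‑methylocta‑2,5‑dien‑1‑yl]‑3‑methoxy‑1,2‑dioxane‑6‑carbaldehyde (C3 anomers)
Conditions: NaIO4, THF–H2O (pH 7 buffer), 0 °C
Reagents that add atoms: none
Why: Malaprade glycol cleavage; periodate does not affect the dialkyl peroxide, the peroxyacetal or the alkenes, and C6 is quaternary so the new aldehyde cannot epimerise.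

Step 19
Reactants: 32 (4R,6R)‑4‑ethyl‑6‑[(2E,4R,5E)‑4‑ethyl‑2‑methylocta‑2,5‑dien‑1‑yl]‑3‑methoxy‑1,2‑dioxane‑6‑carbaldehyde
Product: 33 (4R,6R)‑6‑ethenyl‑4‑ethyl‑6‑[(2E,4R,5E)‑4‑ethyl‑2‑methylocta‑2,5‑dien‑1‑yl]‑3‑methoxy‑1,2‑dioxane (C3 anomers)
Conditions: Ph3PCH3Br (1.3 equiv), KN(SiMe3)2 (1.25 equiv), THF, 0 °C; then 32, −78 → 0 °C
Reagents that add atoms: methyltriphenylphosphonium bromide, C[P+](c1ccccc1)(c1ccccc1)c1ccccc1.[Br-]
Why: Wittig methylenation with a salt‑free ylide used in slight excess at low temperature, where addition to the aldehyde should be faster than attack on the hindered tertiary dialkyl peroxide or abstraction of the C3 hydrogen.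

Step 20
Reactants: 33 (4R,6R)‑6‑ethenyl‑4‑ethyl‑6‑[(2E,4R,5E)‑4‑ethyl‑2‑methylocta‑2,5‑dien‑1‑yl]‑3‑methoxy‑1,2‑dioxane
Product: 34 (4R,6R)‑4,6‑diethyl‑6‑[(2E,4R,5E)‑4‑ethyl‑2‑methylocta‑2,5‑dien‑1‑yl]‑3‑methoxy‑1,2‑dioxane (C3 anomers)
Conditions: 2‑nitrobenzenesulfonylhydrazide (added in portions), Et3N, CH2Cl2, rt; stopped when 33 is consumed
Reagents that add atoms: none
Why: diimide reduction, a concerted syn transfer of two hydrogens that does not cleave O–O bonds; the monosubstituted vinyl group should react faster than the 1,2‑disubstituted and trisubstituted chain alkenes, and portionwise generation of the reagent is meant to exploit that rate difference.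

Step 21
Reactants: 34 (4R,6R)‑4,6‑diethyl‑6‑[(2E,4R,5E)‑4‑ethyl‑2‑methylocta‑2,5‑dien‑1‑yl]‑3‑methoxy‑1,2‑dioxane
Product: 36 methyl 2‑[(3R,4R,6R)‑4,6‑diethyl‑6‑[(2E,4R,5E)‑4‑ethyl‑2‑methylocta‑2,5‑dien‑1‑yl]‑1,2‑dioxan‑3‑yl]acetate, via peroxycarbenium ion 35 (not isolated)
Conditions: CH2=C(OMe)OSiMe2t‑Bu (3 equiv), TiCl4 (1.1 equiv), CH2Cl2, −78 °C; aq. NaHCO3
Reagents that add atoms: tert‑butyl[(1‑methoxyethenyl)oxy]dimethylsilane, C=C(OC)O[Si](C)(C)C(C)(C)C
Why: TiCl4 binds the more basic methoxy oxygen of either anomer and releases the cyclic peroxycarbenium ion 35, which the silyl ketene acetal traps in a Mukaiyama‑type addition, a substitution known for 3‑alkoxy‑1,2‑dioxanes and ‑dioxolanes. C3 should become (R) by axial attack on the half‑chair that keeps the C4 ethyl group pseudo‑equatorial, since the other half‑chair forces the C4 ethyl group and the C6 chain into a 1,3‑diaxial contact; axial entry places the acetate arm cis to the C4 ethyl group.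

## Compound list

1 | (2E)‑pent‑2‑enal | CC/C=C/C=O | starting material
2 | rac‑(4E)‑hept‑4‑en‑3‑ol | CC/C=C/C(O)CC | intermediate
3 | (3R,4E)‑hept‑4‑en‑3‑ol | CC/C=C/[C@H](O)CC | intermediate
4 | (3R,4E)‑hept‑4‑en‑3‑yl pyridine‑2‑carboxylate | CC/C=C/[C@H](OC(=O)c1ccccn1)CC | intermediate
5 | prop‑2‑yn‑1‑ol | C#CCO | starting material
6 | dimethyl[(1E)‑3‑(dimethylalumanyloxy)‑2‑methylprop‑1‑en‑1‑yl]alumane | C[Al](C)/C=C(\C)CO[Al](C)C | intermediate
7 | (2E)‑3‑iodo‑2‑methylprop‑2‑en‑1‑ol | OC/C(C)=C/I | intermediate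
8 | tert‑butyl{[(2E)‑3‑iodo‑2‑methylprop‑2‑en‑1‑yl]oxy}dimethylsilane | CC(C)(C)[Si](C)(C)OC/C(C)=C/I | intermediate
9 | [(1E)‑3‑(tert‑butyldimethylsilyloxy)‑2‑methylprop‑1‑en‑1‑yl]lithium | [Li]/C=C(\C)CO[Si](C)(C)C(C)(C)C | intermediate
10 | [(1E)‑3‑(tert‑butyldimethylsilyloxy)‑2‑methylprop‑1‑en‑1‑yl]magnesium bromide | Br[Mg]/C=C(\C)CO[Si](C)(C)C(C)(C)C | intermediate
11 | bromomagnesium bis[(1E)‑3‑(tert‑butyldimethylsilyloxy)‑2‑methylprop‑1‑en‑1‑yl]cuprate | CC(C)(C)[Si](C)(C)OC/C(C)=C/[Cu-]/C=C(\C)CO[Si](C)(C)C(C)(C)C.[Mg+]Br | intermediate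
12 | tert‑butyl{[(2E,4R,5E)‑4‑ethyl‑2‑methylocta‑2,5‑dien‑1‑yl]oxy}dimethylsilane | CC/C=C/[C@H](/C=C(\C)CO[Si](C)(C)C(C)(C)C)CC | intermediate
13 | (2E,4R,5E)‑4‑ethyl‑2‑methylocta‑2,5‑dien‑1‑ol | CC/C=C/[C@H](/C=C(\C)CO)CC | intermediate
14 | (2E,4R,5E)‑1‑bromo‑4‑ethyl‑2‑methylocta‑2,5‑diene | CC/C=C/[C@H](/C=C(\C)CBr)CC | intermediate
15 | methyl prop‑2‑ynoate | C#CC(=O)OC | starting material
16 | methyl (5E,7R,8E)‑7‑ethyl‑5‑methylundeca‑5,8‑dien‑2‑ynoate | CC/C=C/[C@H](/C=C(\C)CC#CC(=O)OC)CC | intermediate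
17 | (4R)‑4‑benzyl‑1,3‑oxazolidin‑2‑one | O=C1N[C@H](Cc2ccccc2)CO1 | starting material
18 | butanoyl chloride | CCCC(Cl)=O | starting material
19 | (4R)‑4‑benzyl‑3‑butanoyl‑1,3‑oxazolidin‑2‑one | CCCC(=O)N1[C@H](Cc2ccccc2)COC1=O | intermediate
20 | trichloro{[(1Z)‑1‑[(4R)‑4‑benzyl‑2‑oxo‑1,3‑oxazolidin‑3‑yl]but‑1‑en‑1‑yl]oxy}titanium | CC/C=C(\O[Ti](Cl)(Cl)Cl)N1[C@H](Cc2ccccc2)COC1=O | intermediate
21 | (4R)‑4‑benzyl‑3‑[(2S)‑2‑(dimethoxymethyl)butanoyl]‑1,3‑oxazolidin‑2‑one | CC[C@@H](C(OC)OC)C(=O)N1[C@H](Cc2ccccc2)COC1=O | intermediate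
22 | (2R)‑2‑(dimethoxymethyl)butan‑1‑ol | CC[C@@H](C(OC)OC)CO | intermediate
23 | (2S)‑2‑(iodomethyl)‑1,1‑dimethoxybutane | CC[C@@H](C(OC)OC)CI | intermediate
24 | [(2S)‑2‑(dimethoxymethyl)butyl]lithium | [Li]C[C@@H](CC)C(OC)OC | intermediate
25 | [(2S)‑2‑(dimethoxymethyl)butyl]copper | [Cu]C[C@@H](CC)C(OC)OC | intermediate
26 | methyl (2E,5E,7R,8E)‑2‑cuprio‑3‑[(2R)‑2‑(dimethoxymethyl)butyl]‑7‑ethyl‑5‑methylundeca‑2,5,8‑trienoate | CC/C=C/[C@H](/C=C(\C)C/C(=C(/[Cu])C(=O)OC)C[C@@H](CC)C(OC)OC)CC | intermediate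
27 | methyl (2Z,5E,7R,8E)‑3‑[(2R)‑2‑(dimethoxymethyl)butyl]‑7‑ethyl‑5‑methylundeca‑2,5,8‑trienoate | CC/C=C/[C@H](/C=C(\C)C/C(=C\C(=O)OC)C[C@@H](CC)C(OC)OC)CC | intermediate
28 | (2Z,5E,7R,8E)‑3‑[(2R)‑2‑(dimethoxymethyl)butyl]‑7‑ethyl‑5‑methylundeca‑2,5,8‑trien‑1‑ol | CC/C=C/[C@H](/C=C(\C)C/C(=C\CO)C[C@@H](CC)C(OC)OC)CC | intermediate
29 | [(2R,3S)‑3‑[(2R)‑2‑(dimethoxymethyl)butyl]‑3‑[(2E,4R,5E)‑4‑ethyl‑2‑methylocta‑2,5‑dien‑1‑yl]oxiran‑2‑yl]methanol | CC/C=C/[C@H](/C=C(\C)C[C@]1(C[C@@H](CC)C(OC)OC)O[C@@H]1CO)CC | intermediate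
30 | (2R,3R,5E,7R,8E)‑3‑[(2R)‑2‑(dimethoxymethyl)butyl]‑7‑ethyl‑3‑hydroperoxy‑5‑methylundeca‑5,8‑diene‑1,2‑diol | CC/C=C/[C@H](/C=C(\C)C[C@](OO)(C[C@@H](CC)C(OC)OC)[C@H](O)CO)CC | intermediate
31 | (1R)‑1‑[(4R,6R)‑4‑ethyl‑6‑[(2E,4R,5E)‑4‑ethyl‑2‑methylocta‑2,5‑dien‑1‑yl]‑3‑methoxy‑1,2‑dioxan‑6‑yl]ethane‑1,2‑diol (C3 anomers) | CC/C=C/[C@H](/C=C(\C)C[C@@]1([C@H](O)CO)C[C@@H](CC)C(OC)OO1)CC | intermediate
32 | (4R,6R)‑4‑ethyl‑6‑[(2E,4R,5E)‑4‑ethyl‑2‑methylocta‑2,5‑dien‑1‑yl]‑3‑methoxy‑1,2‑dioxane‑6‑carbaldehyde (C3 anomers) | CC/C=C/[C@H](/C=C(\C)C[C@@]1(C=O)C[C@@H](CC)C(OC)OO1)CC | intermediate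
33 | (4R,6R)‑6‑ethenyl‑4‑ethyl‑6‑[(2E,4R,5E)‑4‑ethyl‑2‑methylocta‑2,5‑dien‑1‑yl]‑3‑methoxy‑1,2‑dioxane (C3 anomers) | CC/C=C/[C@H](/C=C(\C)C[C@@]1(C=C)C[C@@H](CC)C(OC)OO1)CC | intermediate
34 | (4R,6R)‑4,6‑diethyl‑6‑[(2E,4R,5E)‑4‑ethyl‑2‑methylocta‑2,5‑dien‑1‑yl]‑3‑methoxy‑1,2‑dioxane (C3 anomers) | CC/C=C/[C@H](/C=C(\C)C[C@@]1(CC)C[C@@H](CC)C(OC)OO1)CC | intermediate
35 | (4R,6R)‑4,6‑diethyl‑6‑[(2E,4R,5E)‑4‑ethyl‑2‑methylocta‑2,5‑dien‑1‑yl]‑1,2‑dioxan‑3‑ylium (peroxycarbenium ion) | CC/C=C/[C@H](/C=C(\C)C[C@@]1(CC)C[C@@H](CC)C=[O+]O1)CC | intermediate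
36 | methyl 2‑[(3R,4R,6R)‑4,6‑diethyl‑6‑[(2E,4R,5E)‑4‑ethyl‑2‑methylocta‑2,5‑dien‑1‑yl]‑1,2‑dioxan‑3‑yl]acetate | CC/C=C/[C@H](/C=C(\C)C[C@@]1(CC)C[C@@H](CC)[C@@H](CC(=O)OC)OO1)CC | target

## Step count and least certain steps

Total: 21 steps. Longest linear sequence: 15 steps (1, 2, 3, 6, 7, 8, 9, 14–21).

Step 14 (key step). The most likely failure is loss of geometric purity, because the alkenylcopper adduct can equilibrate through its allenoate form if the mixture warms before protonation. Proton transfer from the doubly activated C4 methylene of 16 to the organometallic, and 1,3‑elimination or coupling during the iodine–lithium exchange, would lower conversion.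
Fallback, from 16 and 23, returning at 27: the geometry is still set by a syn‑addition to 16, but the C5–C6 bond is made by cross‑coupling. Syn‑stannylcupration of 16 with Me3SnCu·SMe2 (THF, −78 °C, MeOH present) should give methyl (2E,5E,7R,8E)‑7‑ethyl‑5‑methyl‑3‑(trimethylstannyl)undeca‑2,5,8‑trienoate F1. Iododestannylation with retention (I2, CH2Cl2, 0 °C) gives methyl (2E,5E,7R,8E)‑7‑ethyl‑3‑iodo‑5‑methylundeca‑2,5,8‑trienoate F2. Zinc insertion into 23 (Zn, LiCl, THF) gives [(2S)‑2‑(dimethoxymethyl)butyl]zinc iodide F3, and Negishi coupling of F2 with F3 (PdCl2(dppf), THF, rt) proceeds with retention at the alkene to give 27.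

Step 17. Two processes threaten it. Opening of the tertiary epoxide may gain SN1 character, with partial loss of inversion at C6 or participation of an acetal oxygen. The glycol oxygens may also capture the C3 carbon in place of the hydroperoxide.
Fallback, from 29, returning at 36: the glycol capture is accepted and the endgame reordered. After perhydrolysis, acid treatment without methanol (camphorsulfonic acid, CH2Cl2) should drive both the hydroperoxide and the secondary hydroxyl onto C3 to give the bicyclic peroxy‑acetal [8‑ethyl‑1‑[(2E,4R,5E)‑4‑ethyl‑2‑methylocta‑2,5‑dien‑1‑yl]‑2,3,5‑trioxabicyclo[2.2.2]octan‑6‑yl]methanol F4. TiCl4 binds its ether oxygen and not a peroxide oxygen, so the same kind of cation as 35 is formed and trapped by the silyl ketene acetal to give methyl 2‑[(3R,4R,6R)‑6‑[(1R)‑1,2‑dihydroxyethyl]‑4‑ethyl‑6‑[(2E,4R,5E)‑4‑ethyl‑2‑methylocta‑2,5‑dien‑1‑yl]‑1,2‑dioxan‑3‑yl]acetate F5. Glycol cleavage (NaIO4) gives methyl 2‑[(3R,4R,6R)‑4‑ethyl‑6‑[(2E,4R,5E)‑4‑ethyl‑2‑methylocta‑2,5‑dien‑1‑yl]‑6‑formyl‑1,2‑dioxan‑3‑yl]acetate F6, Wittig methylenation gives methyl 2‑[(3R,4R,6R)‑6‑ethenyl‑4‑ethyl‑6‑[(2E,4R,5E)‑4‑ethyl‑2‑methylocta‑2,5‑dien‑1‑yl]‑1,2‑dioxan‑3‑yl]acetate F7, and diimide reduction gives 36.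

Step 21. The risk is poor facial selectivity at C3: the incoming nucleophile is gauche to the neighbouring C4 ethyl group on the stereoelectronically preferred axial path, so attack from the opposite face (3,4‑trans product) may compete. Ring‑opening ionisation is a lesser concern.
Fallback, from 34, returning at 36: the order of bond formation at C3 is reversed, which is useful if the cation proves to be attacked mainly anti to the C4 ethyl group. Hydrolysis of 34 (aq. AcOH, THF) gives (4R,6R)‑4,6‑diethyl‑6‑[(2E,4R,5E)‑4‑ethyl‑2‑methylocta‑2,5‑dien‑1‑yl]‑1,2‑dioxan‑3‑ol F8. Oxidation (Dess–Martin periodinane) gives (4R,6R)‑4,6‑diethyl‑6‑[(2E,4R,5E)‑4‑ethyl‑2‑methylocta‑2,5‑dien‑1‑yl]‑1,2‑dioxan‑3‑one F9. Addition of the lithium enolate of methyl acetate (LiN(i‑Pr)2, THF, −78 °C) gives methyl 2‑[(4R,6R)‑4,6‑diethyl‑6‑[(2E,4R,5E)‑4‑ethyl‑2‑methylocta‑2,5‑dien‑1‑yl]‑3‑hydroxy‑1,2‑dioxan‑3‑yl]acetate F10. Ionic reduction (Et3SiH, BF3·OEt2, CH2Cl2, −78 °C) then delivers hydride to the face that the carbon nucleophile preferred, which leaves the acetate arm cis to the C4 ethyl group in 36.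

Step 20. The likely failure is over‑reduction: the vinyl group sits on a quaternary carbon and is only moderately faster than the 1,2‑disubstituted chain alkene, so some C5'=C6' reduction may accompany full conversion.
Fallback, from 32, returning at 34 (no alkene reduction): condensation of 32 with 4‑methylbenzenesulfonylhydrazide gives the 4‑methylbenzenesulfonylhydrazone of 32 F11, and silylation (t‑BuMe2SiOTf, Et3N) gives its N‑(tert‑butyldimethylsilyl) derivative F12. Addition of MeLi at −78 °C to the C=N bond, followed by AcOH in CF3CH2OH, expels sulfinate and dinitrogen from the resulting diazene and leaves the ethyl group of 34.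

Step 6. The two allyl termini of 4 both carry ethyl groups, so any direct α‑substitution or syn pathway gives the enantiomer of 12; erosion of the C4' configuration is the main risk, with E/Z leakage in the new alkene second.
Fallback, from 22, returning at 13: C4' is taken from the auxiliary‑derived centre of 22, which has the correct sense. Oxidation (Dess–Martin periodinane) gives (2R)‑2‑(dimethoxymethyl)butanal F13. Julia–Kocienski olefination with 1‑phenyl‑5‑(propylsulfonyl)‑1H‑tetrazole and KN(SiMe3)2 gives (3E,5R)‑5‑(dimethoxymethyl)hept‑3‑ene F14. Mild acetal hydrolysis gives (2R,3E)‑2‑ethylhex‑3‑enal F15, which is used at once in a Wittig reaction with ethyl 2‑(triphenylphosphoranylidene)propanoate to give ethyl (2E,4R,5E)‑4‑ethyl‑2‑methylocta‑2,5‑dienoate F16. Reduction with i‑Bu2AlH gives 13.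

Step 9. The product has a CH2 group between an alkene and an ynoate, and base‑induced isomerisation to allenic or conjugated esters, or SN2' coupling, may lower the yield.
Fallback, from 14, returning at 16: copper‑catalysed coupling of 14 with ethynylmagnesium bromide (CuBr·SMe2 cat., THF) gives (4E,6R,7E)‑6‑ethyl‑4‑methyldeca‑4,7‑dien‑1‑yne F17. Deprotonation of the terminal alkyne (n‑BuLi, THF, −78 °C) and acylation with methyl chloroformate gives 16 without exposing the ynoate to base.

## Further compounds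

F1 | step 14 | methyl (2E,5E,7R,8E)‑7‑ethyl‑5‑methyl‑3‑(trimethylstannyl)undeca‑2,5,8‑trienoate | CC/C=C/[C@H](/C=C(\C)C/C(=C\C(=O)OC)[Sn](C)(C)C)CC
F2 | step 14 | methyl (2E,5E,7R,8E)‑7‑ethyl‑3‑iodo‑5‑methylundeca‑2,5,8‑trienoate | CC/C=C/[C@H](/C=C(\C)C/C(I)=C\C(=O)OC)CC
F3 | step 14 | [(2S)‑2‑(dimethoxymethyl)butyl]zinc iodide | I[Zn]C[C@@H](CC)C(OC)OC
F4 | step 17 | [8‑ethyl‑1‑[(2E,4R,5E)‑4‑ethyl‑2‑methylocta‑2,5‑dien‑1‑yl]‑2,3,5‑trioxabicyclo[2.2.2]octan‑6‑yl]methanol | CC/C=C/[C@H](/C=C(\C)C[C@@]12C[C@@H](CC)[C@@H](OO1)O[C@@H]2CO)CC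
F5 | step 17 | methyl 2‑[(3R,4R,6R)‑6‑[(1R)‑1,2‑dihydroxyethyl]‑4‑ethyl‑6‑[(2E,4R,5E)‑4‑ethyl‑2‑methylocta‑2,5‑dien‑1‑yl]‑1,2‑dioxan‑3‑yl]acetate | CC/C=C/[C@H](/C=C(\C)C[C@@]1([C@H](O)CO)C[C@@H](CC)[C@@H](CC(=O)OC)OO1)CC
F6 | step 17 | methyl 2‑[(3R,4R,6R)‑4‑ethyl‑6‑[(2E,4R,5E)‑4‑ethyl‑2‑methylocta‑2,5‑dien‑1‑yl]‑6‑formyl‑1,2‑dioxan‑3‑yl]acetate | CC/C=C/[C@H](/C=C(\C)C[C@@]1(C=O)C[C@@H](CC)[C@@H](CC(=O)OC)OO1)CC
F7 | step 17 | methyl 2‑[(3R,4R,6R)‑6‑ethenyl‑4‑ethyl‑6‑[(2E,4R,5E)‑4‑ethyl‑2‑methylocta‑2,5‑dien‑1‑yl]‑1,2‑dioxan‑3‑yl]acetate | CC/C=C/[C@H](/C=C(\C)C[C@@]1(C=C)C[C@@H](CC)[C@@H](CC(=O)OC)OO1)CC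
F8 | step 21 | (4R,6R)‑4,6‑diethyl‑6‑[(2E,4R,5E)‑4‑ethyl‑2‑methylocta‑2,5‑dien‑1‑yl]‑1,2‑dioxan‑3‑ol | CC/C=C/[C@H](/C=C(\C)C[C@@]1(CC)C[C@@H](CC)C(O)OO1)CC
F9 | step 21 | (4R,6R)‑4,6‑diethyl‑6‑[(2E,4R,5E)‑4‑ethyl‑2‑methylocta‑2,5‑dien‑1‑yl]‑1,2‑dioxan‑3‑one | CC/C=C/[C@H](/C=C(\C)C[C@@]1(CC)C[C@@H](CC)C(=O)OO1)CC
F10 | step 21 | methyl 2‑[(4R,6R)‑4,6‑diethyl‑6‑[(2E,4R,5E)‑4‑ethyl‑2‑methylocta‑2,5‑dien‑1‑yl]‑3‑hydroxy‑1,2‑dioxan‑3‑yl]acetate | CC/C=C/[C@H](/C=C(\C)C[C@@]1(CC)C[C@@H](CC)C(O)(CC(=O)OC)OO1)CC
F11 | step 20 | 4‑methylbenzenesulfonylhydrazone of 32 | CC/C=C/[C@H](/C=C(\C)C[C@@]1(/C=N/NS(=O)(=O)c2ccc(C)cc2)C[C@@H](CC)C(OC)OO1)CC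
F12 | step 20 | N‑(tert‑butyldimethylsilyl)‑4‑methylbenzenesulfonylhydrazone of 32 | CC/C=C/[C@H](/C=C(\C)C[C@@]1(/C=N/N([Si](C)(C)C(C)(C)C)S(=O)(=O)c2ccc(C)cc2)C[C@@H](CC)C(OC)OO1)CC
F13 | step 6 | (2R)‑2‑(dimethoxymethyl)butanal | CC[C@@H](C(OC)OC)C=O
F14 | step 6 | (3E,5R)‑5‑(dimethoxymethyl)hept‑3‑ene | CC/C=C/[C@H](C(OC)OC)CC
F15 | step 6 | (2R,3E)‑2‑ethylhex‑3‑enal | CC/C=C/[C@H](C=O)CC
F16 | step 6 | ethyl (2E,4R,5E)‑4‑ethyl‑2‑methylocta‑2,5‑dienoate | CC/C=C/[C@H](/C=C(\C)C(=O)OCC)CC
F17 | step 9 | (4E,6R,7E)‑6‑ethyl‑4‑methyldeca‑4,7‑dien‑1‑yne | CC/C=C/[C@H](/C=C(\C)CC#C)CC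
A1 | alternative 1 | 6‑[(1R)‑1,2‑dihydroxyethyl]‑1,2‑dioxane with a 2‑(tert‑butyldiphenylsilyloxy)ethyl group at C3 | CC/C=C/[C@H](/C=C(\C)C[C@@]1([C@H](O)CO)C[C@@H](CC)[C@@H](CCO[Si](c2ccccc2)(c2ccccc2)C(C)(C)C)OO1)CC
A2 | alternative 1 | open‑chain C3 hydroperoxide carrying the trisubstituted epoxy alcohol | CC/C=C/[C@H](/C=C(\C)C[C@]1(C[C@@H](CC)[C@@H](CCO[Si](c2ccccc2)(c2ccccc2)C(C)(C)C)OO)O[C@@H]1CO)CC
A3 | alternative 2 | (2S,3S)‑5‑(tert‑butyldiphenylsilyloxy)‑2‑ethyl‑3‑hydroxypentanal | O=C[C@@H](CC)[C@@H](O)CCO[Si](c1ccccc1)(c1ccccc1)C(C)(C)C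
A4 | alternative 2 | 3‑(tert‑butyldiphenylsilyloxy)propanal | O=CCCO[Si](c1ccccc1)(c1ccccc1)C(C)(C)C
A5 | alternative 2 | butanal | CCCC=O
A6 | alternative 2 | (S)‑pyrrolidine‑2‑carboxylic acid | OC(=O)[C@@H]1CCCN1
A7 | alternative 3 | 3‑methoxy‑6‑vinyl‑1,2‑dioxane with the chain at C6 (C3 anomer drawn arbitrarily) | CC/C=C/[C@H](/C=C(\C)C[C@@]1(C=C)C[C@@H](CC)[C@@H](OC)OO1)CC
A8 | alternative 3 | 3,6‑dimethoxy‑1,2‑dioxane with the chain at C6 (anomeric centres open) | CC/C=C/[C@H](/C=C(\C)CC1(OC)C[C@@H](CC)C(OC)OO1)CC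
A9 | alternative 3 | potassium ethenyltrifluoroborate | C=C[B-](F)(F)F.[K+]
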